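## Retrosynthetic overview

1. Target 37 ⇐ dimethoxyquinone 36 ⇐ tetramethoxyarene 35: the quinone ring is unmasked last (oxidative demethylation, then selective saponification), and C4=CH2 comes from Wittig methylenation of the C4 ketone 34.
2. C11–aryl bond: 2,3,5,6-tetramethoxyphenyllithium adds to the C9 aldehyde 25, followed by radical deoxygenation.
3. C8 is set by OH-directed hydrogenation. The C9 quaternary centre is set by a [2,3]-Wittig–Still shift from the 7α-allylic alcohol 19, which comes from ketoreductase reduction of enone 18.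
4. Enone 18 comes from the C9 ketone 12 (methylation, Saegusa oxidation, MeLi, oxidative 1,3-transposition). The C4 oxygen and the trans ring fusion come from hydroboration of the Δ4 alkene 8.
5. The decalin comes from (S)-Wieland–Miescher ketone. Ring B is the starting cyclohexane-1,3-dione; ring A is closed onto it by proline-catalysed Robinson annulation (sets C10), followed by a ketoreductase reduction. The quinone ring comes from purchased 1,2,4,5-tetramethoxybenzene.

Assumption/convention: names use decalin locants C1–C10 (C10 = CH3-bearing ring-fusion carbon, C5 = ring-fusion CH, ring A = C1–C5 + C10, ring B = C5–C10, C11 = CH2 between C9 and the quinone ring), β is the face of the C10 methyl, and transient mechanistic species and pre-work-up salts of products are not numbered.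

## Route

Step 1
Reactants: 1 2-methylcyclohexane-1,3-dione; 2 but-3-en-2-one
Product: 3 2-methyl-2-(3-oxobutyl)cyclohexane-1,3-dione
Conditions: Et3N (1 mol %), neat, 23 °C
Reagents that add atoms: none
Why: Michael addition of the acidic 1,3-dione carbon to the enone gives the prochiral triketone without side reactions.

Step 2
Reactants: 3 2-methyl-2-(3-oxobutyl)cyclohexane-1,3-dione
Product: 5 (S)-Wieland–Miescher ketone, via cis-fused ketol 4 (not isolated)
Conditions: L-proline (5 mol %), DMSO, 35 °C, 4 d; recrystallise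
Reagents that add atoms: none
Why: Hajos–Parrish–Eder–Sauer–Wiechert aldol condensation (Robinson annulation closing ring A), in which the proline enamine attacks one enantiotopic ring carbonyl and sets C10 as S (about 70% ee crude, raised by crystallisation and by step 3).

Step 3
Reactants: 5 (S)-Wieland–Miescher ketone
Product: 6 (4aS,5S)-5-hydroxy-4a-methyl-4,4a,5,6,7,8-hexahydronaphthalen-2(3H)-one (9β-OH)
Conditions: ketoreductase (NADPH-dependent alcohol dehydrogenase, (S)-carbinol-forming), NADP+ (cat.), iPrOH (10% v/v) as hydride donor, potassium phosphate buffer pH 7.0, 30 °C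
Reagents that add atoms: none
Why: enzymatic carbonyl reduction that touches only the saturated C9 ketone, delivers hydride anti to the methyl (9β-OH) and accepts only the (S)-enantiomer, so residual (R)-5 stays a ketone and is separated, giving 6 in >99% ee.

Step 4
Reactants: 6 (4aS,5S)-hydroxy enone
Product: 7 C3 ethylene dithioketal of 6
Conditions: HS(CH2)2SH (1.2 equiv), BF3·OEt2 (0.3 equiv), MeOH, 0 → 23 °C
Reagents that add atoms: ethane-1,2-dithiol SCCS
Why: Lewis-acid thioacetalisation of the only carbonyl left; with dithiolanes the C4=C5 double bond stays where it is.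

Step 5
Reactants: 7 C3 ethylene dithioketal
Product: 8 9β-hydroxy-10β-methyl-Δ4-octalin [(1S,8aS)-8a-methyl-1,2,3,4,6,7,8,8a-octahydronaphthalen-1-ol]
Conditions: Raney Ni (W-2), EtOH, reflux
Reagents that add atoms: none
Why: Mozingo desulfurisation removes the C3 oxygen function and leaves the trisubstituted C4=C5 alkene as the handle for C4.

Step 6
Reactants: 8 9β-hydroxy-10β-methyl-Δ4-octalin
Product: 10 10β-methyl-trans-decalin-4α,9β-diol, via organoborane 9 (not isolated)
Conditions: BH3·THF (3 equiv), THF, 0 → 23 °C; then 3 M NaOH, 30% H2O2, 0 → 40 °C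
Reagents that add atoms: hydrogen peroxide OO
Why: hydroboration–oxidation, with syn addition from the α face (anti to the axial C10 methyl and the 9β-oxygen) and boron at the less substituted C4, sets C5-H α (trans ring fusion) and puts oxygen on C4.

Step 7
Reactants: 10 trans-decalin-4α,9β-diol
Product: 11 4α-(tert-butyldimethylsilyloxy)-10β-methyl-trans-decalin-9β-ol
Conditions: TBSCl (1.1 equiv), imidazole (2.5 equiv), DMF, 0 °C
Reagents that add atoms: tert-butyldimethylsilyl chloride CC(C)(C)[Si](C)(C)Cl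
Why: selective silylation, since the C4 carbinol reacts much faster than the neopentyl C9 carbinol next to the quaternary C10 (as for 3-OH versus 17-OH in steroids).

Step 8
Reactants: 11 4α-silyloxy-9β-ol
Product: 12 4α-(tert-butyldimethylsilyloxy)-10β-methyl-trans-decalin-9-one
Conditions: Pr4N[RuO4] (5 mol %), N-methylmorpholine N-oxide (1.5 equiv), 4 Å MS, CH2Cl2, 23 °C
Reagents that add atoms: none
Why: Ley–Griffith oxidation of the hindered secondary alcohol under neutral conditions that leave the silyl ether alone.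

Step 9
Reactants: 12 4α-silyloxy-9-ketone
Product: 14 4α-silyloxy-8,10β-dimethyl-trans-decalin-9-one (C8 epimers), via lithium enolate 13 (not isolated)
Conditions: LiN(iPr)2 (1.1 equiv), THF, −78 °C; MeI (1.5 equiv), −78 → 0 °C
Reagents that add atoms: iodomethane CI
Why: enolate alkylation is regiospecific because C8 is the only enolisable position (C10 is quaternary); the C8 configuration is erased in step 10.

Step 10
Reactants: 14 8-methyl-9-ketone
Product: 16 4α-silyloxy-8,10β-dimethyl-trans-Δ7-octalin-9-one, via trimethylsilyl enol ether 15 (not isolated)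
Conditions: TMSOTf (1.3 equiv), Et3N (2 equiv), CH2Cl2, 0 °C; concentrate; Pd(OAc)2 (1.05 equiv), MeCN, 23 °C
Reagents that add atoms: none
Why: Saegusa–Ito oxidation, in which the palladium enolate from the only possible silyl enol ether undergoes β-hydride elimination into the ring to give the 8-methyl enone.

Step 11
Reactants: 16 8-methyl-Δ7-en-9-one
Product: 17 4α-silyloxy-8,9α,10β-trimethyl-trans-Δ7-octalin-9β-ol
Conditions: MeLi (2 equiv), Et2O, −78 → 0 °C; then H2O
Reagents that add atoms: methyllithium [Li]C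
Why: 1,2-addition of the small, hard organolithium to the enone carbonyl (attack anti to the C10 methyl); either C9 epimer serves because this centre is lost in step 12.

Step 12
Reactants: 17 tertiary allylic alcohol
Product: 18 4α-silyloxy-8,9,10β-trimethyl-trans-Δ8-octalin-7-one
Conditions: [C5H5NH][CrO3Cl] (2 equiv), 4 Å MS, CH2Cl2, 23 °C
Reagents that add atoms: pyridinium chlorochromate [O-][Cr](=O)(=O)Cl.c1cc[nH+]cc1
Why: Dauben–Babler oxidative 1,3-transposition, in which the tertiary allylic chromate ester undergoes a [3,3] shift to the unhindered C7 and is oxidised, giving the tetrasubstituted enone.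

Step 13
Reactants: 18 Δ8-en-7-one
Product: 19 (7R)-4α-silyloxy-8,9,10β-trimethyl-trans-Δ8-octalin-7α-ol
Conditions: ketoreductase ((R)-carbinol-forming, chosen from a panel), NADP+ (cat.), iPrOH (15% v/v), DMSO (5% v/v), potassium phosphate buffer pH 7.0, 30 °C
Reagents that add atoms: none
Why: enzymatic 1,2-reduction under catalyst control delivers hydride to the β face and gives the pseudoaxial 7α-alcohol, overriding the substrate's preference for the 7β-alcohol; this centre is then relayed to C9 and C8.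

Step 14
Reactants: 19 7α-allylic alcohol
Product: 21 7α-(tributylstannylmethoxy) ether of 19, via potassium alkoxide 20 (not isolated)
Conditions: KH (1.5 equiv), THF, 0 °C; Bu3SnCH2I (1.3 equiv), 18-crown-6 (cat.), 0 → 23 °C
Reagents that add atoms: tributyl(iodomethyl)stannane CCCC[Sn](CCCC)(CCCC)CI
Why: Williamson etherification with the reactive primary iodide installs the carbanion precursor without touching the carbinol configuration.

Step 15
Reactants: 21 stannylmethyl ether
Product: 23 4α-silyloxy-9α-(hydroxymethyl)-8,9β,10β-trimethyl-trans-Δ7-octalin, via alkoxymethyllithium 22 (not isolated)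
Conditions: n-BuLi (1.5 equiv), THF, −78 → −20 °C; then H2O
Reagents that add atoms: none
Why: tin–lithium exchange then [2,3]-Wittig–Still rearrangement, which is suprafacial, so CH2O moves from the pseudoaxial 7α-oxygen to the α face of C9 (anti to the axial C10 methyl), setting C9 with CH2OH α and CH3 β and shifting the alkene to C7=C8.

Step 16
Reactants: 23 homoallylic alcohol
Product: 24 4α-silyloxy-9α-(hydroxymethyl)-8β,9β,10β-trimethyl-trans-decalin
Conditions: [Ir(cod)(PCy3)(py)]PF6 (5 mol %), H2 (1 atm), CH2Cl2, 23 °C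
Reagents that add atoms: none
Why: hydroxyl-directed hydrogenation, in which the cationic iridium binds the α-face CH2OH and delivers H2 to the same face of C7=C8, so C8-H is α and the C8 methyl is β, cis to the other two methyls.

Step 17
Reactants: 24 saturated primary alcohol
Product: 25 4α-silyloxy-8β,9β,10β-trimethyl-trans-decalin-9α-carbaldehyde
Conditions: Pr4N[RuO4] (5 mol %), N-methylmorpholine N-oxide (1.5 equiv), 4 Å MS, CH2Cl2, 23 °C
Reagents that add atoms: none
Why: Ley–Griffith oxidation stops at the aldehyde, which has no α-hydrogen and cannot epimerise.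

Step 18
Reactants: 25 9α-carbaldehyde; 26 1,2,4,5-tetramethoxybenzene
Product: 28 9α-[hydroxy(2,3,5,6-tetramethoxyphenyl)methyl] decalin (C11 epimers), via aryllithium 27 (not isolated)
Conditions: 26 (2 equiv), n-BuLi (1.9 equiv), TMEDA, THF, 0 °C, 1 h; then 25, −78 → 0 °C; H2O
Reagents that add atoms: none
Why: directed ortho-lithiation between two methoxy groups, then 1,2-addition of the aryllithium to the non-enolisable aldehyde; the new carbinol centre is removed in step 20.

Step 19
Reactants: 28 benzylic alcohol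
Product: 31 O-alkyl S-methyl dithiocarbonate of 28, via sodium alkoxide 29 (not isolated), via sodium xanthate 30 (not isolated)
Conditions: NaH (3 equiv), THF, 0 → 23 °C; CS2 (5 equiv); MeI (5 equiv)
Reagents that add atoms: carbon disulfide S=C=S; iodomethane CI
Why: xanthate formation uses the small electrophile CS2, which reaches even this hindered alkoxide, and there is no β-hydrogen on C9 for Chugaev elimination.

Step 20
Reactants: 31 xanthate
Product: 32 4α-silyloxy-8β,9β,10β-trimethyl-9α-(2,3,5,6-tetramethoxybenzyl)-trans-decalin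
Conditions: Bu3SnH (2 equiv), AIBN (0.2 equiv), toluene, 110 °C
Reagents that add atoms: none
Why: Barton–McCombie deoxygenation through a benzylic radical, which avoids the cationic rearrangement that threatens this neopentyl position.

Step 21
Reactants: 32 silyl ether
Product: 33 8β,9β,10β-trimethyl-9α-(2,3,5,6-tetramethoxybenzyl)-trans-decalin-4α-ol
Conditions: Bu4NF (3 equiv), THF, 50 °C
Reagents that add atoms: none
Why: fluoride desilylation; nothing else in the molecule responds to fluoride.

Step 22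
Reactants: 33 4α-ol
Product: 34 8β,9β,10β-trimethyl-9α-(2,3,5,6-tetramethoxybenzyl)-trans-decalin-4-one
Conditions: Pr4N[RuO4] (5 mol %), N-methylmorpholine N-oxide (1.5 equiv), 4 Å MS, CH2Cl2, 23 °C
Reagents that add atoms: none
Why: Ley–Griffith oxidation under neutral conditions, so the C5 centre next to the new ketone is not disturbed.

Step 23
Reactants: 34 C4 ketone
Product: 35 3-{[8β,9β,10β-trimethyl-4-methylene-trans-decalin-9α-yl]methyl}-1,2,4,5-tetramethoxybenzene
Conditions: Ph3PCH3Br (3 equiv), KOtBu (2.8 equiv), toluene, 23 → 80 °C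
Reagents that add atoms: methyltriphenylphosphonium bromide C[P+](c1ccccc1)(c1ccccc1)c1ccccc1.[Br-]
Why: Wittig methylenation; the trans ring fusion should be the more stable arrangement at C5, so any reversible enolisation is not expected to erode it.

Step 24
Reactants: 35 tetramethoxyarene
Product: 36 2,5-dimethoxy-3-{[8β,9β,10β-trimethyl-4-methylene-trans-decalin-9α-yl]methyl}-1,4-benzoquinone
Conditions: (NH4)2Ce(NO3)6 (2.5 equiv), MeCN–H2O (2:1), 0 °C, 15 min
Reagents that add atoms: water O
Why: oxidative demethylation of a para-dimethoxy pair to the p-quinone; both para pairs give the same quinone by symmetry, and the 1,1-disubstituted alkene survives the short, cold reaction.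

Step 25
Reactants: 36 dimethoxyquinone
Product: 37 target, 2-hydroxy-5-methoxy-3-{[8β,9β,10β-trimethyl-4-methylene-trans-decalin-9α-yl]methyl}-1,4-benzoquinone
Conditions: 2 M KOH (aq.), MeOH–THF, 0 → 23 °C; then 1 M HCl
Reagents that add atoms: potassium hydroxide [K+].[OH-]
Why: regioselective saponification (addition–elimination) of the vinylogous ester whose methoxy group is twisted out of conjugation by the neighbouring side chain; the resulting vinylogous carboxylate is deactivated, so the second methoxy stays.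

## Compound list

1 | 2-methylcyclohexane-1,3-dione | CC1C(=O)CCCC1=O | starting material
2 | but-3-en-2-one (methyl vinyl ketone) | CC(=O)C=C | starting material
3 | 2-methyl-2-(3-oxobutyl)cyclohexane-1,3-dione | CC(=O)CCC1(C)C(=O)CCCC1=O | intermediate
4 | cis-fused ketol, (4aS,8aS)-4a-hydroxy-8a-methyloctahydronaphthalene-1,6-dione (OH cis to CH3) | O=C1CC[C@@]2(C)[C@@](O)(C1)CCCC2=O | intermediate (not isolated)
5 | (S)-Wieland–Miescher ketone, (S)-8a-methyl-3,4,8,8a-tetrahydronaphthalene-1,6(2H,7H)-dione | O=C1CC[C@@]2(C)C(=C1)CCCC2=O | intermediate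
6 | (4aS,5S)-5-hydroxy-4a-methyl-4,4a,5,6,7,8-hexahydronaphthalen-2(3H)-one (9β-OH, cis to CH3) | O=C1CC[C@@]2(C)C(=C1)CCC[C@@H]2O | intermediate
7 | C3 ethylene dithioketal (spiro-1,3-dithiolane) of 6 | S1CCSC12CC[C@@]3(C)C(=C2)CCC[C@@H]3O | intermediate
8 | 9β-hydroxy-10β-methyl-Δ4-octalin, (1S,8aS)-8a-methyl-1,2,3,4,6,7,8,8a-octahydronaphthalen-1-ol | C1CC[C@@]2(C)C(=C1)CCC[C@@H]2O | intermediate
9 | organoborane from 8 (drawn as 4α-BH2, 5α-H, 9β-OBH2) | B[C@@H]1CCC[C@@]2(C)[C@H]1CCC[C@@H]2OB | intermediate (not isolated)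
10 | 10β-methyl-trans-decalin-4α,9β-diol (5α-H) | O[C@@H]1CCC[C@@]2(C)[C@H]1CCC[C@@H]2O | intermediate
11 | 4α-(tert-butyldimethylsilyloxy)-10β-methyl-trans-decalin-9β-ol | CC(C)(C)[Si](C)(C)O[C@@H]1CCC[C@@]2(C)[C@H]1CCC[C@@H]2O | intermediate
12 | 4α-(tert-butyldimethylsilyloxy)-10β-methyl-trans-decalin-9-one | CC(C)(C)[Si](C)(C)O[C@@H]1CCC[C@@]2(C)[C@H]1CCCC2=O | intermediate
13 | lithium Δ8-enolate of 12 | CC(C)(C)[Si](C)(C)O[C@@H]1CCC[C@@]2(C)[C@H]1CCC=C2O[Li] | intermediate (not isolated)
14 | 4α-silyloxy-8,10β-dimethyl-trans-decalin-9-one (C8 epimers, C8 left undefined) | CC(C)(C)[Si](C)(C)O[C@@H]1CCC[C@@]2(C)[C@H]1CCC(C)C2=O | intermediate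
15 | 9-(trimethylsilyloxy)-Δ8 enol ether of 14 | CC(C)(C)[Si](C)(C)O[C@@H]1CCC[C@@]2(C)[C@H]1CCC(C)=C2O[Si](C)(C)C | intermediate (not isolated)
16 | 4α-silyloxy-8,10β-dimethyl-trans-Δ7-octalin-9-one | CC(C)(C)[Si](C)(C)O[C@@H]1CCC[C@@]2(C)[C@H]1CC=C(C)C2=O | intermediate
17 | 4α-silyloxy-8,9α,10β-trimethyl-trans-Δ7-octalin-9β-ol | CC(C)(C)[Si](C)(C)O[C@@H]1CCC[C@@]2(C)[C@H]1CC=C(C)[C@]2(C)O | intermediate
18 | 4α-silyloxy-8,9,10β-trimethyl-trans-Δ8-octalin-7-one | CC(C)(C)[Si](C)(C)O[C@@H]1CCC[C@@]2(C)[C@H]1CC(=O)C(C)=C2C | intermediate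
19 | (7R)-4α-silyloxy-8,9,10β-trimethyl-trans-Δ8-octalin-7α-ol | CC(C)(C)[Si](C)(C)O[C@@H]1CCC[C@@]2(C)[C@H]1C[C@@H](O)C(C)=C2C | intermediate
20 | potassium alkoxide of 19 | CC(C)(C)[Si](C)(C)O[C@@H]1CCC[C@@]2(C)[C@H]1C[C@@H]([O-])C(C)=C2C.[K+] | intermediate (not isolated)
21 | 7α-(tributylstannylmethoxy) ether of 19 | CC(C)(C)[Si](C)(C)O[C@@H]1CCC[C@@]2(C)[C@H]1C[C@@H](OC[Sn](CCCC)(CCCC)CCCC)C(C)=C2C | intermediate
22 | 7α-(lithiomethoxy) ether | CC(C)(C)[Si](C)(C)O[C@@H]1CCC[C@@]2(C)[C@H]1C[C@@H](OC[Li])C(C)=C2C | intermediate (not isolated)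
23 | 4α-silyloxy-9α-(hydroxymethyl)-8,9β,10β-trimethyl-trans-Δ7-octalin | CC(C)(C)[Si](C)(C)O[C@@H]1CCC[C@@]2(C)[C@H]1CC=C(C)[C@@]2(C)CO | intermediate
24 | 4α-silyloxy-9α-(hydroxymethyl)-8β,9β,10β-trimethyl-trans-decalin | CC(C)(C)[Si](C)(C)O[C@@H]1CCC[C@@]2(C)[C@H]1CC[C@H](C)[C@@]2(C)CO | intermediate
25 | 4α-silyloxy-8β,9β,10β-trimethyl-trans-decalin-9α-carbaldehyde | CC(C)(C)[Si](C)(C)O[C@@H]1CCC[C@@]2(C)[C@H]1CC[C@H](C)[C@@]2(C)C=O | intermediate
26 | 1,2,4,5-tetramethoxybenzene | COc1cc(OC)c(OC)cc1OC | starting material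
27 | 2,3,5,6-tetramethoxyphenyllithium | [Li]c1c(OC)c(OC)cc(OC)c1OC | intermediate (not isolated)
28 | 9α-[hydroxy(2,3,5,6-tetramethoxyphenyl)methyl]-4α-silyloxy-8β,9β,10β-trimethyl-trans-decalin (C11 epimers) | CC(C)(C)[Si](C)(C)O[C@@H]1CCC[C@@]2(C)[C@H]1CC[C@H](C)[C@@]2(C)C(O)c1c(OC)c(OC)cc(OC)c1OC | intermediate
29 | sodium alkoxide of 28 | CC(C)(C)[Si](C)(C)O[C@@H]1CCC[C@@]2(C)[C@H]1CC[C@H](C)[C@@]2(C)C([O-])c1c(OC)c(OC)cc(OC)c1OC.[Na+] | intermediate (not isolated)
30 | sodium O-alkyl dithiocarbonate (xanthate salt) of 28 | CC(C)(C)[Si](C)(C)O[C@@H]1CCC[C@@]2(C)[C@H]1CC[C@H](C)[C@@]2(C)C(OC(=S)[S-])c1c(OC)c(OC)cc(OC)c1OC.[Na+] | intermediate (not isolated)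
31 | O-alkyl S-methyl dithiocarbonate of 28 | CC(C)(C)[Si](C)(C)O[C@@H]1CCC[C@@]2(C)[C@H]1CC[C@H](C)[C@@]2(C)C(OC(=S)SC)c1c(OC)c(OC)cc(OC)c1OC | intermediate
32 | 4α-silyloxy-8β,9β,10β-trimethyl-9α-(2,3,5,6-tetramethoxybenzyl)-trans-decalin | CC(C)(C)[Si](C)(C)O[C@@H]1CCC[C@@]2(C)[C@H]1CC[C@H](C)[C@@]2(C)Cc1c(OC)c(OC)cc(OC)c1OC | intermediate
33 | 8β,9β,10β-trimethyl-9α-(2,3,5,6-tetramethoxybenzyl)-trans-decalin-4α-ol | O[C@@H]1CCC[C@@]2(C)[C@H]1CC[C@H](C)[C@@]2(C)Cc1c(OC)c(OC)cc(OC)c1OC | intermediate
34 | 8β,9β,10β-trimethyl-9α-(2,3,5,6-tetramethoxybenzyl)-trans-decalin-4-one | O=C1CCC[C@@]2(C)[C@H]1CC[C@H](C)[C@@]2(C)Cc1c(OC)c(OC)cc(OC)c1OC | intermediate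
35 | 3-{[8β,9β,10β-trimethyl-4-methylene-trans-decalin-9α-yl]methyl}-1,2,4,5-tetramethoxybenzene | C=C1CCC[C@@]2(C)[C@H]1CC[C@H](C)[C@@]2(C)Cc1c(OC)c(OC)cc(OC)c1OC | intermediate
36 | 2,5-dimethoxy-3-{[8β,9β,10β-trimethyl-4-methylene-trans-decalin-9α-yl]methyl}-1,4-benzoquinone | C=C1CCC[C@@]2(C)[C@H]1CC[C@H](C)[C@@]2(C)CC1=C(OC)C(=O)C=C(OC)C1=O | intermediate
37 | 2-hydroxy-5-methoxy-3-{[8β,9β,10β-trimethyl-4-methylene-trans-decalin-9α-yl]methyl}-1,4-benzoquinone (CNP0109104.1) | C=C1CCC[C@@]2(C)[C@H]1CC[C@H](C)[C@@]2(C)CC1=C(O)C(=O)C=C(OC)C1=O | target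

## Step count and risks

Total step count: 25. Longest linear sequence: 25 steps (1 → 37); arene 26 is used as purchased.

The three steps most likely to fail:

Step 15 ([2,3]-Wittig–Still shift building the quaternary C9 next to the quaternary C10 on a tetrasubstituted alkene; [1,2]-shift or simple protonation may compete). The fallback sets out from allylic alcohol 19 and returns at 23. Heating 19 with Me2NCH(OMe)2 in xylene at 150 °C generates an alkoxy(amino)carbene that undergoes the Büchi [2,3] rearrangement under neutral thermal conditions, with the same suprafacial α delivery, to give the β,γ-unsaturated 9α-(N,N-dimethylcarboxamide) F3. Reduction of this amide with LiEt3BH (THF, 0 → 23 °C) gives the primary alcohol 23.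

Step 13 (a ketoreductase may not accept the hindered, lipophilic tetrasubstituted enone, or may give the wrong epimer). The fallback sets out from enone 18 and returns at 19. Luche reduction (NaBH4, CeCl3·7H2O, MeOH, −40 °C) gives the 7β-allylic alcohol F1 by axial hydride attack. Mitsunobu inversion (4-nitrobenzoic acid, PPh3, DIAD, THF, 0 °C) converts it to the 7α 4-nitrobenzoate F2, and methanolysis (K2CO3, MeOH, 23 °C) releases 19.

Step 25 (mono-hydrolysis may give the regioisomer or run on to the dihydroxyquinone). The fallback sets out from 36 and returns at 37. Both vinylogous esters are saponified on purpose (2 M NaOH, MeOH–THF, 60 °C; then dilute HCl) to the 2,5-dihydroxyquinone F4. This is then mono-O-methylated under equilibrating conditions (MeOH, BF3·OEt2 cat., 23 °C), which puts the methyl on the unhindered, fully conjugated oxygen remote from the side chain and gives 37.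

## Further compounds

F1 | step 13 | (7S)-4α-silyloxy-8,9,10β-trimethyl-trans-Δ8-octalin-7β-ol | CC(C)(C)[Si](C)(C)O[C@@H]1CCC[C@@]2(C)[C@H]1C[C@H](O)C(C)=C2C
F2 | step 13 | 7α 4-nitrobenzoate of 19 | CC(C)(C)[Si](C)(C)O[C@@H]1CCC[C@@]2(C)[C@H]1C[C@@H](OC(=O)c3ccc(cc3)[N+](=O)[O-])C(C)=C2C
F3 | step 15 | 4α-silyloxy-8,9β,10β-trimethyl-trans-Δ7-octalin-9α-(N,N-dimethylcarboxamide) | CC(C)(C)[Si](C)(C)O[C@@H]1CCC[C@@]2(C)[C@H]1CC=C(C)[C@@]2(C)C(=O)N(C)C
F4 | step 25 | 2,5-dihydroxy-3-{[8β,9β,10β-trimethyl-4-methylene-trans-decalin-9α-yl]methyl}-1,4-benzoquinone | C=C1CCC[C@@]2(C)[C@H]1CC[C@H](C)[C@@]2(C)CC1=C(O)C(=O)C=C(O)C1=O
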